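Assumption: the SMILES of the target holds no stereodescriptor, the molecule has no stereocentre, and rotation about its C(aryl)–O bonds is taken to be fast at room temperature. Bromoiesol A is therefore treated as achiral, and no step has to set configuration.

## Analysis of the target

Bromoiesol A (13) is a linear, ortho-linked triaryl diether, HO–ring A–O–ring B–O–ring C, with seven bromine atoms. The atom labels used throughout are:
- ring A: C1 (OH), C2 (O to ring B), C3 and C5 (Br)
- ring B: C1 (O to ring A), C2 (O to ring C), C3, C4 and C5 (Br), C6 (H)
- ring C: C1' (O), C2' and C4' (Br)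

There is no stereocentre and no ring fusion, so the problem is one of regiochemistry and chemoselectivity on three flat rings. Both ether bonds are crowded, each with three ortho substituents: OH, Br3 and O–ring C around the A–O–B bond, and O–ring A, Br3 and Br2' around the B–O–C bond.

The bromine pattern shows to which ring each oxygen belongs. The oxygen on C2(A) lies ortho/para to Br3 and Br5 of ring A, whereas the free OH on C1(A) is meta to both, so the ring A bromines cannot come from bromination of the free phenol. The oxygen on C2(B) lies ortho/para to Br3 and Br5 of ring B.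

The feature that invites the key move is the vicinal pair C1(B)–O / C2(B)–O. C1(B) must accept an oxygen that belongs to ring A (electrophilic carbon), while O on C2(B) is the phenol oxygen of ring B itself (nucleophile). This 1,2-ambiphilic pattern is the retron of an o-quinone diazide, a carbene carbon next to a carbonyl group.

The seven C–Br bonds exclude Pd, Ni, hot Cu, organolithium reagents and hydrogenolysis. Every 2-aryloxyphenoxide on the way, including that of 13, is open in hot base to Smiles migration and to closure of a dibenzo-p-dioxin.

The hard points are telling apart the two oxygens of ring B, which differ only by Br3 versus H6, and making two hindered C–O bonds without a metal that inserts into C–Br.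

## Retrosynthetic reasoning

**Cut 1, 13 ⇒ 11 (through 12): the O–CH3 bond on O1 of ring A.** The methyl group fixes which of the two vicinal oxygens of ring A is arylated and leaves one free OH per fragment in the key step. The forward reaction has to cleave an alkyl aryl ether beside two diaryl ethers, under acidic and cold conditions in which no phenoxide exists.

**Cut 2, 11 ⇒ 4 + 9 + 8 (through 10): both ether bonds of ring B at once, C1(B)–O and O(C2 of B)–C1'(C).**
- Cutting here leaves three monocyclic pieces with three, two and two bromines. In each piece the halogen pattern follows the innate directing effects of its own oxygen.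
- Cutting C2(A)–O instead would make ring B a nucleophile at both oxygens. They would then have to be told apart by protecting groups.
- Ring B is taken back to its dearomatized form 4. Its diazo carbon is the electrophile for the OH of 9, and its carbonyl oxygen becomes the phenoxide of 10 only after aromatization. That phenoxide is then arylated by 8.
- The forward reaction has to capture a quinoid carbene with a hindered phenol and then transfer one aryl group from iodine(III), all in the presence of seven C–Br bonds.

**Cut 3, 4 ⇒ 3 ⇒ 2 ⇒ 1: the C=N2 group goes back to an amine and a nitro group, and two C–Br bonds (C3 and C5 of ring B) are cut.** The OH/NO2 pair of 1 is the source of all regiochemical information in ring B: the OH ends next to Br3, the nitrogen next to H6. In 1 the OH, the nitro group and the bromine all direct to the same two carbons, so the forward bromination needs no control element.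

**Cut 4, 8 ⇒ 5 + 6 (through 7): the C–I bond to the trimethoxyphenyl dummy ligand.** Ring C arrives with its two bromines in place, and 6 has three equivalent positions, so the forward electrophilic substitution has one possible outcome.

**Fragment 9 is bought.** Its OH is ortho/para to both bromines, which is exactly the relation of the bridging oxygen to Br3 and Br5 of ring A.

## Alternatives that were turned down

**Alternative 1:** the textbook route cuts the two ether bonds one after the other as SNAr (or Ullmann) bonds and grows the chain from ring C.
- Forward sequence: 2,4-dibromophenol A1 would displace the fluoride of 3,4,5-tribromo-2-fluorobenzaldehyde A2 to give 3,4,5-tribromo-2-(2,4-dibromophenoxy)benzaldehyde A3. A Dakin or Baeyer–Villiger oxidation would turn the formyl group into O1 of ring B, giving 3,4,5-tribromo-2-(2,4-dibromophenoxy)phenol A4. The same pair of operations with 3,5-dibromo-2-fluorobenzaldehyde A5, via aldehyde A6, would end at 13.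
- Two bonds cost four consecutive operations on the growing chain, so nothing is convergent.
- A2 needs two successive low-temperature deprotonations of polybromofluorobenzenes, in which ortho-bromoaryl anions are prone to halogen dance and aryne formation.
- The formyl group of A2 activates C4–Br (para) as well as C2–F.
- The phenoxide of A4 has to be heated with base in a dipolar solvent while its oxygen sits in position for a six-membered closure onto C2'–Br of ring C.
- A copper-catalysed version would have to pick one carbon–halogen bond among up to seven C–Br bonds.

**Alternative 2:** the biomimetic cut forms the same two bonds by anodic or one-electron oxidative coupling of phenoxyl radicals.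
- Forward sequence: A1 with 3,4,5-tribromophenol A7 to give A4, then A4 with 3,5-dibromophenol A8 to give 13.
- The bromophenols have nearly the same oxidation potential, so nothing favours cross-coupling over homo-coupling.
- A1 has its own free ortho carbon and would dimerize to 2,4-dibromo-6-(2,4-dibromophenoxy)phenol A9.
- In A7 and A8 the bromines are meta to the OH, so they do not block the carbons of high spin density. A8 keeps a free para carbon.
- Every product is again an oxidizable phenol, so chain growth cannot be stopped.

**Alternative 3:** all seven C–Br bonds are cut, the bromine-free skeleton 2-(2-phenoxyphenoxy)phenol A10 is assembled first, and it is brominated seven times in one operation.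
- The free OH of ring A directs to C4 and C6, whereas the target needs C3 and C5.
- On ring B the third bromine has to choose between C3 and C6, which differ only in the remote aryl group on the neighbouring oxygen.
- The forcing conditions that a third bromine on ring B requires would carry ring C beyond the 2',4' stage.
- The step looks short, but it has no element that secures any of the three patterns.

Key step: step 5

## Route

Step 1
Reactants: 1 5-bromo-2-nitrophenol
Product: 2 2,3,4-tribromo-6-nitrophenol
Conditions: Br2 (2.4 equiv), AcOH, 25 to 80 °C
Reagents that add atoms: bromine, BrBr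
Why: Electrophilic aromatic bromination; the OH (ortho/para), the nitro group (meta) and the bromine (ortho) of 1 all point to C4 and C6, and the only other free carbon is ortho to the nitro group and meta to the OH, so the reaction should stop at the tribromide.

Step 2
Reactants: 2 2,3,4-tribromo-6-nitrophenol
Product: 3 6-amino-2,3,4-tribromophenol
Conditions: Na2S2O4 (4 equiv), THF/H2O, 50 °C, under N2
Reagents that add atoms: none
Why: Dithionite reduction of a nitroarene runs by electron transfer to the nitro group and leaves aryl bromides alone, unlike catalytic hydrogenation; the air-sensitive aminophenol is taken on at once.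

Step 3
Reactants: 3 6-amino-2,3,4-tribromophenol
Product: 4 2,3,4-tribromo-6-diazocyclohexa-2,4-dien-1-one (o-quinone diazide of ring B)
Conditions: t-BuONO (1.3 equiv), AcOH/MeCN, 0 °C, dark; kept cold and used fresh
Reagents that add atoms: tert-butyl nitrite, CC(C)(C)ON=O
Why: Diazotization of an o-aminophenol with an alkyl nitrite; the diazonium group forms next to a strongly acidic OH, whose proton is lost to give the neutral diazide, and the halide-free medium avoids exchange of Br4, which is para to the diazo carbon.

Step 4
Reactants: 5 2,4-dibromo-1-iodobenzene; 6 1,3,5-trimethoxybenzene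
Product: 8 (2,4-dibromophenyl)(2,4,6-trimethoxyphenyl)iodonium tosylate, via hydroxy(tosyloxy)iodoarene 7 (not isolated)
Conditions: mCPBA (1.1 equiv), TsOH·H2O (1.1 equiv), MeCN, 75 °C; then 6 (1.05 equiv), 75 °C to rt; trituration with Et2O
Reagents that add atoms: p-toluenesulfonic acid, Cc1ccc(cc1)S(=O)(=O)O
Why: One-pot synthesis of an unsymmetrical diaryliodonium salt; the peracid oxidizes the iodide in the presence of the sulfonic acid to the iodine(III) species 7 (its OH oxygen comes from the peracid and leaves as water), which attacks the very electron-rich arene 6 by electrophilic aromatic substitution at one of three equivalent positions.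

Step 5
Reactants: 4 2,3,4-tribromo-6-diazocyclohexa-2,4-dien-1-one; 9 2,4-dibromo-6-methoxyphenol; 8 (2,4-dibromophenyl)(2,4,6-trimethoxyphenyl)iodonium tosylate
Product: 11 1,2,3-tribromo-4-(2,4-dibromophenoxy)-5-(2,4-dibromo-6-methoxyphenoxy)benzene, via insertion phenol 10 (not isolated)
Conditions: 9 (1.1 equiv), Rh2(esp)2 (1 mol %), DCE, 60 °C, dark, 4 added over 3 h; then 8 (1.3 equiv), Cs2CO3 (2.5 equiv), MeCN, 50 °C, same flask
Reagents that add atoms: none
Why: Proposed new method: Rh2(esp)2 expels the diazo nitrogen of 4 and gives an electrophilic quinoid carbene at C1 of ring B, the hydroxyl oxygen of 9 adds to it, and proton transfer from the oxonium ylide to the former carbonyl oxygen aromatizes ring B to 10, so that a phenol oxygen is joined to the ortho carbon of another phenol, two centres of like (nucleophilic) polarity. The closest known reaction types are the Rh(II)-catalysed O–H insertion of 1,2-diazonaphthoquinones into alcohols and water and the O–H insertion of α-diazocarbonyl compounds into phenols; new is the pairing of a benzenoid, polybrominated o-quinone diazide with a phenol to make a diaryl ether. Regiochemistry is a matter of constitution and not of selectivity: the carbon that bore nitrogen (next to H6) takes the oxygen of ring A and the carbonyl oxygen (next to Br3) becomes the only free phenol, so the two oxygens of ring B are told apart by the OH/NO2 pair of 1. Chemoselectivity needs O–H capture to beat azo coupling, C-arylation and Wolff ring contraction: in 9 both ortho positions and the para position are blocked (Br, OMe, Br), the medium is neutral, and 60 °C in the dark lies below the thermal and photochemical threshold of the contraction. Phenol 10 competes with 9 for the carbene, but it is the weaker nucleophile (three bromines, no methoxy group), and slow addition keeps the stationary concentration of 4 low. The second stage is the known metal-free O-arylation of phenoxides with diaryliodonium salts: the phenoxide of 10 binds to the iodine of 8 and ligand coupling transfers the electron-poorer, ortho-substituted 2,4-dibromophenyl group, while the trimethoxyphenyl group stays on iodine as a dummy ligand. Neither Rh(II) nor iodine(III) inserts into C–Br bonds, and carbonate at 50 °C is too mild for Smiles migration or dibenzo-p-dioxin closure of the phenoxide of 10. No ring is closed and no stereocentre is formed.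

Step 6
Reactants: 11 1,2,3-tribromo-4-(2,4-dibromophenoxy)-5-(2,4-dibromo-6-methoxyphenoxy)benzene
Product: 13 bromoiesol A, via aryloxydibromoborane 12 (not isolated)
Conditions: BBr3 (3 equiv), CH2Cl2, −78 °C to rt; then H2O, 0 °C
Reagents that add atoms: none
Why: Lewis acid cleavage of an aryl methyl ether; BBr3 binds the most basic oxygen, bromide attacks the methyl carbon in an SN2 step to give 12, and water releases the phenol, whereas the diaryl ether C(sp2)–O bonds cannot be attacked in this way and the acidic medium shuts off all phenoxide-based side paths.

## Compound list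

1 | 5-bromo-2-nitrophenol | Oc1cc(Br)ccc1[N+](=O)[O-] | starting material
2 | 2,3,4-tribromo-6-nitrophenol | Oc1c(Br)c(Br)c(Br)cc1[N+](=O)[O-] | intermediate
3 | 6-amino-2,3,4-tribromophenol | Nc1cc(Br)c(Br)c(Br)c1O | intermediate
4 | 2,3,4-tribromo-6-diazocyclohexa-2,4-dien-1-one | O=C1C(Br)=C(Br)C(Br)=CC1=[N+]=[N-] | intermediate
5 | 2,4-dibromo-1-iodobenzene | Ic1ccc(Br)cc1Br | starting material
6 | 1,3,5-trimethoxybenzene | COc1cc(OC)cc(OC)c1 | starting material
7 | 2,4-dibromo-1-[hydroxy(tosyloxy)-λ3-iodanyl]benzene | Cc1ccc(cc1)S(=O)(=O)OI(O)c1ccc(Br)cc1Br | intermediate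
8 | (2,4-dibromophenyl)(2,4,6-trimethoxyphenyl)iodonium tosylate | COc1cc(OC)c([I+]c2ccc(Br)cc2Br)c(OC)c1.Cc1ccc(cc1)S(=O)(=O)[O-] | intermediate
9 | 2,4-dibromo-6-methoxyphenol | COc1cc(Br)cc(Br)c1O | starting material
10 | 2,3,4-tribromo-6-(2,4-dibromo-6-methoxyphenoxy)phenol | COc1cc(Br)cc(Br)c1Oc1cc(Br)c(Br)c(Br)c1O | intermediate
11 | 1,2,3-tribromo-4-(2,4-dibromophenoxy)-5-(2,4-dibromo-6-methoxyphenoxy)benzene | COc1cc(Br)cc(Br)c1Oc1cc(Br)c(Br)c(Br)c1Oc1ccc(Br)cc1Br | intermediate
12 | dibromo{3,5-dibromo-2-[3,4,5-tribromo-2-(2,4-dibromophenoxy)phenoxy]phenoxy}borane | BrB(Br)Oc1cc(Br)cc(Br)c1Oc1cc(Br)c(Br)c(Br)c1Oc1ccc(Br)cc1Br | intermediate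
13 | bromoiesol A, 3,5-dibromo-2-[3,4,5-tribromo-2-(2,4-dibromophenoxy)phenoxy]phenol | Oc1cc(Br)cc(Br)c1Oc1cc(Br)c(Br)c(Br)c1Oc1ccc(Br)cc1Br | target

## Step count and least certain steps

Total step count: 6. Longest linear sequence: 5 (steps 1, 2, 3, 5, 6). Step 4 is a one-step branch.

**Step 5 (key step, proposed new method).**
- Most likely failure: the hindered, weakly nucleophilic OH of 9 captures the quinoid carbene too slowly. The carbene is then used up by attack of the product phenol (chain growth), by dimerization with unreacted diazide, or by ring contraction.
- Loss of nitrogen may also be sluggish, because three bromines give 4 strong diazonium phenolate character.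
- In the second stage, unreacted 9 also consumes 8.
- The fallback uses known chemistry only, sets out from 2 (with 8 and 9) and comes back at 11; it makes C1 of ring B an iodine(III) electrophile instead of a carbene. O-Arylation of 2 with 8 (Cs2CO3, MeCN, 80 °C) should give 1,2,3-tribromo-4-(2,4-dibromophenoxy)-5-nitrobenzene F1. Reduction with dithionite gives 3,4,5-tribromo-2-(2,4-dibromophenoxy)aniline F2. A Sandmeyer-type iodination (NaNO2, H2SO4/AcOH, then KI) gives 1,2,3-tribromo-4-(2,4-dibromophenoxy)-5-iodobenzene F3. The procedure of step 4 (mCPBA, TsOH, then 6) gives [3,4,5-tribromo-2-(2,4-dibromophenoxy)phenyl](2,4,6-trimethoxyphenyl)iodonium tosylate F4. Metal-free O-arylation of 9 with F4 (Cs2CO3, MeCN, 50 °C) gives 11.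

**Step 3.**
- The diazide may lose nitrogen under light or on warming during isolation.
- Br4, para to the diazo carbon, may be displaced by a nucleophile.
- Freshly formed diazonium species may couple with unreacted aminophenol.
- The fallback sets out from 3 and comes back at 11 without any isolated diazo compound. Diazotization in strong acid with immediate quench by iodide (NaNO2, H2SO4/AcOH, 0 °C, then KI) gives 2,3,4-tribromo-6-iodophenol F5. O-Arylation of F5 with 8 gives the iodide F3, which goes on through the iodonium salt F4 and 9 to 11, as described for step 5.

**Step 4.**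
- Oxidation of the electron-poor, ortho-substituted iodide may be slow, and peracid that is left over would then oxidize 6 before it is iodinated.
- The fallback gives up iodine(III) for ring C, sets out from 10 (isolated after the first stage of step 5) and comes back at 11. SNAr of the phenoxide of 10 on 2-bromo-1-fluoro-4-nitrobenzene F6 (K2CO3, DMF, rt to 40 °C) gives 1,2,3-tribromo-4-(2-bromo-4-nitrophenoxy)-5-(2,4-dibromo-6-methoxyphenoxy)benzene F7. Reduction gives 3-bromo-4-[2,3,4-tribromo-6-(2,4-dibromo-6-methoxyphenoxy)phenoxy]aniline F8. A Sandmeyer bromination (t-BuONO, CuBr2, MeCN) gives 11.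

**Step 1.**
- The reaction may stall after the first bromination, because the second bromine must enter a nitro-deactivated ring at a carbon buttressed by the bromine already present.
- The fallback moves the two OH-directed bromines behind the insertion, sets out from 1 and comes back at 10. Reduction of 1 gives 2-amino-5-bromophenol F9. Diazotization as in step 3 gives 3-bromo-6-diazocyclohexa-2,4-dien-1-one F10. O–H insertion into 9 as in the first stage of step 5 gives 5-bromo-2-(2,4-dibromo-6-methoxyphenoxy)phenol F11. Bromination (Br2, 2 equiv, AcOH/CH2Cl2, 0 °C) is then directed by the free OH of ring B to its ortho and para carbons (C3 and C5), while the twice brominated ring A is much less reactive, and gives 10.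

## Further compounds

F1 | step 5 | 1,2,3-tribromo-4-(2,4-dibromophenoxy)-5-nitrobenzene | O=[N+]([O-])c1cc(Br)c(Br)c(Br)c1Oc1ccc(Br)cc1Br
F2 | step 5 | 3,4,5-tribromo-2-(2,4-dibromophenoxy)aniline | Nc1cc(Br)c(Br)c(Br)c1Oc1ccc(Br)cc1Br
F3 | step 5 | 1,2,3-tribromo-4-(2,4-dibromophenoxy)-5-iodobenzene | Ic1cc(Br)c(Br)c(Br)c1Oc1ccc(Br)cc1Br
F4 | step 5 | [3,4,5-tribromo-2-(2,4-dibromophenoxy)phenyl](2,4,6-trimethoxyphenyl)iodonium tosylate | COc1cc(OC)c([I+]c2cc(Br)c(Br)c(Br)c2Oc2ccc(Br)cc2Br)c(OC)c1.Cc1ccc(cc1)S(=O)(=O)[O-]
F5 | step 3 | 2,3,4-tribromo-6-iodophenol | Oc1c(Br)c(Br)c(Br)cc1I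
F6 | step 4 | 2-bromo-1-fluoro-4-nitrobenzene | O=[N+]([O-])c1ccc(F)c(Br)c1
F7 | step 4 | 1,2,3-tribromo-4-(2-bromo-4-nitrophenoxy)-5-(2,4-dibromo-6-methoxyphenoxy)benzene | COc1cc(Br)cc(Br)c1Oc1cc(Br)c(Br)c(Br)c1Oc1ccc(cc1Br)[N+](=O)[O-]
F8 | step 4 | 3-bromo-4-[2,3,4-tribromo-6-(2,4-dibromo-6-methoxyphenoxy)phenoxy]aniline | COc1cc(Br)cc(Br)c1Oc1cc(Br)c(Br)c(Br)c1Oc1ccc(N)cc1Br
F9 | step 1 | 2-amino-5-bromophenol | Nc1ccc(Br)cc1O
F10 | step 1 | 3-bromo-6-diazocyclohexa-2,4-dien-1-one | O=C1C=C(Br)C=CC1=[N+]=[N-]
F11 | step 1 | 5-bromo-2-(2,4-dibromo-6-methoxyphenoxy)phenol | COc1cc(Br)cc(Br)c1Oc1ccc(Br)cc1O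
A1 | alternative 1 | 2,4-dibromophenol | Oc1ccc(Br)cc1Br
A2 | alternative 1 | 3,4,5-tribromo-2-fluorobenzaldehyde | O=Cc1cc(Br)c(Br)c(Br)c1F
A3 | alternative 1 | 3,4,5-tribromo-2-(2,4-dibromophenoxy)benzaldehyde | O=Cc1cc(Br)c(Br)c(Br)c1Oc1ccc(Br)cc1Br
A4 | alternative 1 | 3,4,5-tribromo-2-(2,4-dibromophenoxy)phenol | Oc1cc(Br)c(Br)c(Br)c1Oc1ccc(Br)cc1Br
A5 | alternative 1 | 3,5-dibromo-2-fluorobenzaldehyde | O=Cc1cc(Br)cc(Br)c1F
A6 | alternative 1 | 3,5-dibromo-2-[3,4,5-tribromo-2-(2,4-dibromophenoxy)phenoxy]benzaldehyde | O=Cc1cc(Br)cc(Br)c1Oc1cc(Br)c(Br)c(Br)c1Oc1ccc(Br)cc1Br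
A7 | alternative 2 | 3,4,5-tribromophenol | Oc1cc(Br)c(Br)c(Br)c1
A8 | alternative 2 | 3,5-dibromophenol | Oc1cc(Br)cc(Br)c1
A9 | alternative 2 | 2,4-dibromo-6-(2,4-dibromophenoxy)phenol | Oc1c(Br)cc(Br)cc1Oc1ccc(Br)cc1Br
A10 | alternative 3 | 2-(2-phenoxyphenoxy)phenol | Oc1ccccc1Oc1ccccc1Oc1ccccc1
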